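## Structural features

The target (C29H26O4) is an achiral macrocyclic bis(bibenzyl). Four benzene rings are tied into one 19-membered ring by two diaryl ether oxygens (ring A–O–ring B, ring C–O–ring D) and two CH2–CH2 bridges (ring B–ring C, ring D–ring A). The shortest path counts 3 (ring A, meta) + 1 + 4 (ring B, para) + 2 + 3 (ring C, meta) + 1 + 3 (ring D, meta) + 2 = 19 atoms.

Ring A carries OMe at C1, the bridge to ring D at C4 (para to OMe) and the ether oxygen at C6 (ortho to OMe), which is the isovanillic pattern. Ring C carries the bridge at C1, the free OH at C4 and the ether oxygen at C5. Ring B is para- and ring D meta-disubstituted.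

There is no stereocentre, so no relative configuration has to be controlled. The only stereogenic atom that appears on the way is a benzylic C–SMe carbon, and it is erased again.

The sensitive groups are:
- the free phenol of ring C, which is nucleophilic and oxidisable and must be masked through the alkylation and base steps;
- the methyl ether of ring A, which must survive the unmasking of that phenol;
- the diaryl ethers, which are robust but exclude dissolving-metal reductions;
- the benzylic position on ring A, whose halides and onium salts ionise easily because of the para methoxyl.

The real difficulty is closing an entropically costly 19-membered carbocycle, and telling four aryl-bound carbon termini apart without protecting-group traffic.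

The feature exploited is the D–A bridge. It is a bond between two benzylic carbons (the CH2 on ring D and the CH2 on ring A C4), exactly the bond a [1,2]-shift in a dibenzyl sulfonium ylide creates. The carbocycle can therefore be reached from a ring one atom larger that contains CH2–S–CH2 and closes by simple thiolate alkylation. Checked atom by atom, the 20-membered sulfide and the 19-membered methylthio macrocycle of the key step map correctly onto the target, and no structural correction is needed.

## Logic of the disconnections

**20 back to 18.** A methylthio group is put back on the ring D benzylic carbon and the ring C hydroxyl is capped as a benzyl ether, so the forward step cleaves one C–S and one O–CH2Ph bond. Both are benzylic bonds to a heteroatom and fall to the same nickel surface, so unmasking and sulfur removal are one operation and the racemic C–SMe centre disappears. The demand is a reductant that leaves the aryl methyl ether, the diaryl ethers and the arenes alone. On its way the step passes through 19.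

**18 back to 15.** The C–C bond between the two benzylic carbons of the D–A bridge is cut, both carbons are reattached to sulfur and the S-methyl group is removed; the forward path runs through 16 and 17. This is the Stevens retron. It replaces the closure of a 19-membered carbocycle by the much easier closure of a 20-membered C–S–C ring, and the C–C bond then forms inside an existing ring. The forward step needs a sulfonium salt that does not ionise, benzylic rather than S-methyl deprotonation, and [1,2]- over [2,3]-migration.

**15 back to 13.** Both C–S bonds are cut, giving a bis(benzylic bromide) and sulfide as a one-atom linchpin; the forward path runs through 14. The gain is an open chain with two identical electrophilic termini, so no differentiation of the ends is required. The demand is dilution, and a medium in which the methoxy-activated bromide on ring A does not solvolyse before sulfur arrives.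

**13 back to 12 and 11.** The two C–Br bonds go back to C–OH and then to two methyl esters. Carrying both benzylic carbons as esters is the main design choice for the precursor. The esters are inert to the ylide, to hydrogenation and to base, they cannot be confused with the aldehyde and phosphonium carbons used for the other bridge, and both are unmasked by one hydride reduction and one bromination. The demand is mild bromination, with the labile dibromide used at once.

**11 back to 10, then to 5 and 8.** The B–C bridge is taken back to a C=C bond and cut by a Wittig disconnection (through 9), with the ylide carbon on ring B and the aldehyde on ring C. This splits the molecule into two diaryl ether halves of similar size, each made in one to three steps. The demands are an olefination base that spares methyl esters and an alkene hydrogenation that spares the benzyl ether; the alkene geometry is irrelevant.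

**5 back to 4, 3, then 1 and 2.** The C–P bond goes back to a benzylic alcohol and to an aldehyde, and the A–O–B ether is cut between oxygen and ring B. The formyl group on ring B first activates fluoride displacement and then becomes the ylide carbon, so no carbon is wasted; ring A arrives with its ester and methoxyl already in place. The demand is only that the hydride reduction distinguishes aldehyde from ester.

**8 back to 6 and 7.** The C–O–D ether is cut between oxygen and ring D. Ring D has no group that could activate nucleophilic substitution, so a copper-mediated oxidative coupling of the phenol with an arylboronic acid is used. It runs at room temperature and tolerates the aldehyde needed for the olefination. The demand is an excess of boronic acid to cover protodeboronation.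

## Other disconnections considered

**Alternative 1: Friedel–Crafts macroacylation.** The cut is the bond between ring A C4 and the acyl carbon of the D–A bridge.
- Forward step: the open-chain ring D arylacetic acid A1 (ring C phenol as mesylate, ring A a plain 2-aryloxyanisole) would be activated with (CF3CO)2O/H3PO4 and should acylate the position para to the methoxyl, closing the 19-membered ketone A2.
- In favour: the carbocycle is closed directly by C–C bond formation with an unfunctionalised C–H as one partner; the methoxyl directs to the right carbon; the mesylate deactivates ring C.
- Against: a cationic acylation has no built-in preference for the intramolecular path, and mixed-anhydride conditions are normally run concentrated, so oligomers are a real concern. Ring A C5 (para to the aryloxy group) and the positions of ring B ortho to oxygen are competing nucleophiles. Ring D needs a one-carbon homologation to the arylacetic acid. After closure the ketone must be deoxygenated and the mesylate cleaved (two operations).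
- Comparison: structurally it is the better plan on one point, since ring A needs no benzylic handle and no sulfur or nickel chemistry is involved. Mechanistically the chosen plan is safer, because the ring is closed by a soft thiolate alkylation and the C–C bond then forms inside the ring. In step count the two are about equal overall; the alternative needs two post-cyclisation steps against one.

**Alternative 2: SNAr macrocyclisation with a formyl activating group.** The cut is the ring A C6–O bond of the A–O–B ether.
- Forward step: the ring B phenoxide of the open chain A3 would displace fluoride ortho to the formyl group of ring A (K2CO3, polar aprotic solvent, dilution, heat) to give the macrocyclic aldehyde A4.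
- In favour: macrocyclic diaryl ether formation by SNAr is a well-established closure mode. The nucleophile/electrophile pair is latent until base and heat are applied. Only fluoride is lost, and the ring is formed at its final size.
- Against: a single ortho formyl group is a much weaker activator than nitro, so forcing temperatures would be needed with an aldehyde present. The formyl group must afterwards be turned into the methoxyl (Baeyer–Villiger or Dakin-type oxidation, hydrolysis, O-methylation) before debenzylation, three to four steps after ring closure. Both CH2–CH2 bridges must be built in the open chain by two separate olefination/hydrogenation sequences while a reactive fluoroaldehyde is carried or masked.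
- Comparison: it is the equal of the chosen plan in reliability of the ring-closing event (both are ionic substitutions under dilution), and better in that no ring contraction is needed. It is clearly worse in step economy after the key step (three to four steps against one) and in the length of the open-chain assembly.

**Alternative 3: oxidative phenol coupling.** The cut is the O–C5 bond of the C–O–D ether.
- Forward step: Tl(NO3)3 (trivalent thallium) would oxidise the 3,5-dibromo-4-hydroxyphenyl ring C of the open bis(bibenzyl) A5. The ring D phenol oxygen would add to a bromine-bearing ortho carbon, and reductive work-up with Zn should give the monobromo macrocycle A6, which one hydrogenolysis converts into 20.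
- In favour: it is biomimetic and needs no phenol protecting group. The two bromine-bearing carbons of ring C are equivalent, so only one regiochemistry is possible. The end-game is a single step.
- Against: it requires a stoichiometric, highly toxic thallium salt. The ring D phenol of A5 has no ortho halogens and a free para position, so it is itself open to oxidation, and the electron-rich ring A is a further oxidisable site. Oxidative macrocyclisations of this kind are generally modest in efficiency. Both bridges and the A–O–B ether must already be in place, so any loss falls on the most advanced intermediate.
- Comparison: it equals the chosen plan in post-cyclisation steps (one each) and is better in protecting-group economy. It is worse in mechanistic control (several oxidisable rings compete, against a closed-shell alkylation followed by an intramolecular shift) and in safety.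

Key step: step 10

Remark on the chemistry: the target has no stereocentre, so the alkene geometry of 10, the configuration at sulfur in 16 and the configuration at C–SMe in 18 are left undefined (mixture or racemate); all three are erased before the end.

## Route

Step 1
Reactants: 1 methyl 3-hydroxy-4-methoxybenzoate (methyl isovanillate); 2 4-fluorobenzaldehyde
Product: 3 methyl 3-(4-formylphenoxy)-4-methoxybenzoate
Conditions: K2CO3, DMF, 130 °C
Reagents that add atoms: none
Why: SNAr (addition–elimination): the para formyl group stabilises the Meisenheimer adduct, fluoride is the best leaving group for this mechanism, and the phenoxide of 1 is the only nucleophile. The non-enolisable aldehyde and the methyl ester tolerate dry carbonate.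

Step 2
Reactants: 3 methyl 3-(4-formylphenoxy)-4-methoxybenzoate
Product: 4 methyl 3-[4-(hydroxymethyl)phenoxy]-4-methoxybenzoate
Conditions: NaBH4, MeOH–THF, 0 °C
Reagents that add atoms: none
Why: Chemoselective borohydride reduction: the aryl aldehyde is reduced within minutes at 0 °C while the benzoate ester is inert to NaBH4.

Step 3
Reactants: 4 methyl 3-[4-(hydroxymethyl)phenoxy]-4-methoxybenzoate
Product: 5 ({4-[2-methoxy-5-(methoxycarbonyl)phenoxy]phenyl}methyl)triphenylphosphonium bromide
Conditions: PPh3·HBr, MeCN, reflux
Reagents that add atoms: triphenylphosphine hydrobromide (PPh3·HBr), [Br-].c1ccc(cc1)[PH+](c1ccccc1)c1ccccc1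
Why: Direct conversion of a benzylic alcohol into its phosphonium salt: protonation and loss of water are assisted by the para aryloxy group, and triphenylphosphine captures the benzylic electrophile. The salt should crystallise and needs no chromatography.

Step 4
Reactants: 6 4-(benzyloxy)-3-hydroxybenzaldehyde; 7 3-(methoxycarbonyl)phenylboronic acid
Product: 8 methyl 3-[2-(benzyloxy)-5-formylphenoxy]benzoate
Conditions: Cu(OAc)2, pyridine, 4 Å MS, CH2Cl2, dry air, rt
Reagents that add atoms: none
Why: Chan–Lam oxidative O-arylation: the aryl group is transmetalated from boron to the copper phenoxide, oxidation to trivalent copper follows, and C–O reductive elimination occurs at room temperature. Ring D needs no activating group, and the aldehyde, benzyl ether and ester are untouched.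

Step 5
Reactants: 5 ({4-[2-methoxy-5-(methoxycarbonyl)phenoxy]phenyl}methyl)triphenylphosphonium bromide; 8 methyl 3-[2-(benzyloxy)-5-formylphenoxy]benzoate
Product: 10 methyl 3-[4-(2-{4-(benzyloxy)-3-[3-(methoxycarbonyl)phenoxy]phenyl}ethenyl)phenoxy]-4-methoxybenzoate (E/Z mixture), via phosphonium ylide 9 (not isolated)
Conditions: K2CO3, 18-crown-6 (cat.), CH2Cl2, reflux
Reagents that add atoms: none
Why: Wittig olefination of an aryl aldehyde with a semi-stabilised benzylic ylide generated by solid–liquid phase transfer; carbonate is too weak to touch the methyl esters. The E/Z mixture is accepted because the double bond is saturated in step 6.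

Step 6
Reactants: 10 stilbene diester (E/Z mixture)
Product: 11 methyl 3-[4-(2-{4-(benzyloxy)-3-[3-(methoxycarbonyl)phenoxy]phenyl}ethyl)phenoxy]-4-methoxybenzoate
Conditions: H2 (1 atm), 10% Pd/C, Ph2S (cat.), EtOAc, rt
Reagents that add atoms: none
Why: Heterogeneous hydrogenation of the stilbene double bond on a sulfide-poisoned palladium surface, which still saturates alkenes but no longer hydrogenolyses aryl benzyl ethers. The esters are inert.

Step 7
Reactants: 11 bibenzyl diester
Product: 12 {3-[4-(2-{4-(benzyloxy)-3-[3-(hydroxymethyl)phenoxy]phenyl}ethyl)phenoxy]-4-methoxyphenyl}methanol
Conditions: LiAlH4, THF, 0 °C to rt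
Reagents that add atoms: none
Why: Hydride reduction of both benzoate esters to the benzylic alcohols in one operation; aryl ethers and the benzyl ether do not react with LiAlH4.

Step 8
Reactants: 12 bis(benzylic) diol
Product: 13 4-(bromomethyl)-2-[4-(2-{4-(benzyloxy)-3-[3-(bromomethyl)phenoxy]phenyl}ethyl)phenoxy]-1-methoxybenzene
Conditions: PBr3, CH2Cl2, 0 °C
Reagents that add atoms: phosphorus tribromide (PBr3), BrP(Br)Br
Why: Bromination of primary benzylic alcohols through their phosphite esters with bromide displacement; both termini react alike. The product, whose ring A bromide is activated by the para methoxyl, is used directly after a short filtration.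

Step 9
Reactants: 13 bis(benzylic bromide)
Product: 15 20-membered cyclic dibenzyl sulfide (bridge ring D–CH2–S–CH2–ring A C4; ring C phenol as benzyl ether), via sodium bromo thiolate 14 (not isolated)
Conditions: Na2S·9H2O on Al2O3, CH2Cl2–EtOH (9:1), rt, slow addition of 13 (final ≤2 mM)
Reagents that add atoms: sodium sulfide (Na2S), [Na+].[Na+].[S-2]
Why: Twofold SN2 alkylation of sulfide: the first displacement gives thiolate 14 (whichever bromide reacts first, the same ring results), which closes the 20-membered ring by intramolecular S-alkylation at a benzylic carbon. Slow addition to the supported reagent keeps the stationary concentration low, and the low-polarity medium suppresses ionisation of the methoxy-activated bromide.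

Step 10
Reactants: 15 20-membered cyclic dibenzyl sulfide
Product: 18 racemic 19-membered macrocycle with SMe on the ring D benzylic carbon (bridge ring D–CH(SMe)–CH2–ring A C4; ring C phenol as benzyl ether), via S-methylsulfonium tetrafluoroborate 16 (not isolated), via sulfonium ylide 17 (not isolated)
Conditions: Me3OBF4, CH2Cl2, 0 °C to rt; evaporate; KOt-Bu, THF, 0 °C to rt
Reagents that add atoms: trimethyloxonium tetrafluoroborate (Me3OBF4), C[O+](C)C.F[B-](F)(F)F
Why: The oxonium salt methylates the only soft nucleophile, the sulfide sulfur, to give 16; tert-butoxide then removes a benzylic proton next to the positive sulfur to give ylide 17, whose S–CH2 bond to the other benzyl group homolyses to a solvent-caged radical pair that recombines at carbon, a [1,2]-Stevens shift. The closest known reaction type is the Stevens ring contraction of S-methylated thiacyclophanes to methylthio-substituted carbocyclic cyclophanes. The 19-membered ring is not closed from an open chain: it arises by contraction of the 20-membered ring, the two radical centres being held together by the rest of the macrocycle, so the C–C bond forms intramolecularly without dilution. The new stereocentre at C–SMe has no controlling element and forms as the racemate, which is acceptable because step 11 converts it into CH2. The step needs [1,2]- rather than [2,3]-(Sommelet–Hauser) migration and deprotonation at a benzylic carbon rather than at S–CH3. Aprotic KOt-Bu in THF and the much higher acidity of the benzylic protons secure this, with the ring D CH2 the most acidic because its ring bears only a meta aryloxy group. The migrating group is then the radical-stabilised 4-methoxy-3-aryloxybenzyl unit of ring A, which gives the drawn regioisomer. Any product of the other benzylic ylide would carry SMe on the ring A carbon and converges on the same bibenzyl in step 11.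

Step 11
Reactants: 18 racemic methylthio macrocycle
Product: 20 target macrocycle (bridge ring D–CH2–CH2–ring A; ring C free phenol), via O-benzyl macrocycle 19 (not isolated)
Conditions: Raney Ni (W-2, large excess), H2 (1 atm), EtOH–THF, reflux
Reagents that add atoms: none
Why: Reductive desulfurisation: nickel hydrogenolyses the benzylic C–S bond first, and with hydrogen present the same surface then cleaves the aryl benzyl ether of 19. The aryl methyl ether, diaryl ethers and arene rings are inert at 1 atm, and the racemic C–SMe centre becomes CH2, so the product is the achiral target.

## Compound list

1 | methyl 3-hydroxy-4-methoxybenzoate | COC(=O)c1ccc(OC)c(O)c1 | starting material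
2 | 4-fluorobenzaldehyde | O=Cc1ccc(F)cc1 | starting material
3 | methyl 3-(4-formylphenoxy)-4-methoxybenzoate | COC(=O)c1ccc(OC)c(Oc2ccc(C=O)cc2)c1 | intermediate
4 | methyl 3-[4-(hydroxymethyl)phenoxy]-4-methoxybenzoate | COC(=O)c1ccc(OC)c(Oc2ccc(CO)cc2)c1 | intermediate
5 | ({4-[2-methoxy-5-(methoxycarbonyl)phenoxy]phenyl}methyl)triphenylphosphonium bromide | COC(=O)c1ccc(OC)c(Oc2ccc(C[P+](c3ccccc3)(c3ccccc3)c3ccccc3)cc2)c1.[Br-] | intermediate
6 | 4-(benzyloxy)-3-hydroxybenzaldehyde | O=Cc1ccc(OCc2ccccc2)c(O)c1 | starting material
7 | 3-(methoxycarbonyl)phenylboronic acid | COC(=O)c1cccc(B(O)O)c1 | starting material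
8 | methyl 3-[2-(benzyloxy)-5-formylphenoxy]benzoate | COC(=O)c1cccc(Oc2cc(C=O)ccc2OCc2ccccc2)c1 | intermediate
9 | methyl 4-methoxy-3-{4-[(triphenyl-λ5-phosphanylidene)methyl]phenoxy}benzoate (ylide of 5, not isolated) | COC(=O)c1ccc(OC)c(Oc2ccc(C=P(c3ccccc3)(c3ccccc3)c3ccccc3)cc2)c1 | intermediate
10 | methyl 3-[4-(2-{4-(benzyloxy)-3-[3-(methoxycarbonyl)phenoxy]phenyl}ethenyl)phenoxy]-4-methoxybenzoate, E/Z mixture, geometry undefined | COC(=O)c1ccc(OC)c(Oc2ccc(C=Cc3ccc(OCc4ccccc4)c(Oc4cccc(C(=O)OC)c4)c3)cc2)c1 | intermediate
11 | methyl 3-[4-(2-{4-(benzyloxy)-3-[3-(methoxycarbonyl)phenoxy]phenyl}ethyl)phenoxy]-4-methoxybenzoate | COC(=O)c1ccc(OC)c(Oc2ccc(CCc3ccc(OCc4ccccc4)c(Oc4cccc(C(=O)OC)c4)c3)cc2)c1 | intermediate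
12 | {3-[4-(2-{4-(benzyloxy)-3-[3-(hydroxymethyl)phenoxy]phenyl}ethyl)phenoxy]-4-methoxyphenyl}methanol | COc1ccc(CO)cc1Oc1ccc(CCc2ccc(OCc3ccccc3)c(Oc3cccc(CO)c3)c2)cc1 | intermediate
13 | 4-(bromomethyl)-2-[4-(2-{4-(benzyloxy)-3-[3-(bromomethyl)phenoxy]phenyl}ethyl)phenoxy]-1-methoxybenzene | COc1ccc(CBr)cc1Oc1ccc(CCc2ccc(OCc3ccccc3)c(Oc3cccc(CBr)c3)c2)cc1 | intermediate
14 | sodium thiolate of the mono-substituted chain (S on the ring A benzylic carbon, Br still on the ring D benzylic carbon; not isolated) | COc1ccc(C[S-])cc1Oc1ccc(CCc2ccc(OCc3ccccc3)c(Oc3cccc(CBr)c3)c2)cc1.[Na+] | intermediate
15 | 20-membered cyclic dibenzyl sulfide (ring D–CH2–S–CH2–ring A C4; ring C O-benzyl) | COc1ccc2cc1Oc1ccc(cc1)CCc1ccc(OCc3ccccc3)c(c1)Oc1cccc(c1)CSC2 | intermediate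
16 | S-methylsulfonium tetrafluoroborate of 15 (racemic at sulfur; not isolated) | COc1ccc2cc1Oc1ccc(cc1)CCc1ccc(OCc3ccccc3)c(c1)Oc1cccc(c1)C[S+](C)C2.F[B-](F)(F)F | intermediate
17 | sulfonium ylide, carbanion on the ring D benzylic carbon (not isolated) | COc1ccc2cc1Oc1ccc(cc1)CCc1ccc(OCc3ccccc3)c(c1)Oc1cccc(c1)[CH-][S+](C)C2 | intermediate
18 | racemic 19-membered macrocycle, SMe on the ring D benzylic carbon, ring C O-benzyl | COc1ccc2cc1Oc1ccc(cc1)CCc1ccc(OCc3ccccc3)c(c1)Oc1cccc(c1)C(SC)C2 | intermediate
19 | O-benzyl ether of the target (desulfurised macrocycle; not isolated) | COc1ccc2cc1Oc1ccc(cc1)CCc1ccc(OCc3ccccc3)c(c1)Oc1cccc(c1)CC2 | intermediate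
20 | target macrocycle CNP0132125.0 (achiral) | COc1ccc2cc1Oc1ccc(cc1)CCc1ccc(O)c(c1)Oc1cccc(c1)CC2 | target

## Step count and weak points

Total step count: 11. Longest linear sequence: 10 steps (steps 1, 2, 3, 5, 6, 7, 8, 9, 10, 11); step 4 is the one-step side branch.

**Step 10 (key step).** The sulfonium salt carries a 4-methoxybenzyl-type C–S bond on ring A. Ionisation of that bond before or during the base treatment would open the ring and lead to oligomers. A [2,3]-shift into ring A or ring D, or deprotonation at S–CH3, would divert material into skeletons that desulfurisation does not converge. The fallback removes sulfur as SO2 instead of rearranging around it.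
- It sets out from 15.
- mCPBA (CH2Cl2, 0 °C) should give the cyclic sulfone F1.
- A Ramberg–Bäcklund reaction (CBr2F2, KOH on Al2O3, t-BuOH–CH2Cl2) should contract the ring through the episulfone to the 19-membered macrocyclic stilbene F2 (E/Z mixture).
- Hydrogenation over Pd/C (H2, EtOAc–MeOH) saturates the double bond and cleaves the benzyl ether, so the fallback comes back to the route at 20.

**Step 9.** Intermolecular alkylation may outrun ring closure and give linear and cyclic oligomers, and the ring A bromide may solvolyse before sulfur arrives. The fallback separates C–S bond formation from ring closure.
- It sets out from 13.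
- KSAc (DMF, rt) gives the bis(thioacetate) F3.
- K2CO3 in degassed MeOH–THF frees the dithiol F4 as its thiolate.
- Slow simultaneous addition of this solution and of I2 to a large volume of CH2Cl2–MeOH closes the 21-membered cyclic disulfide F5.
- P(NEt2)3 in benzene at rt extrudes one sulfur atom (phosphine attack at sulfur, then benzylic displacement by the tethered thiolate), and the fallback comes back at 15.

**Step 4.** Protodeboronation and oxidative homocoupling of the electron-poor boronic acid may be faster than C–O coupling with the ortho-alkoxy phenol, leaving 6 unconverted. The fallback is an Ullmann ether synthesis. From 6 with methyl 3-iodobenzoate, CuI (monovalent copper iodide, catalytic), picolinic acid and K3PO4 in DMSO at 90 °C, it comes back at 8 without any new intermediate.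

**Step 11.** Sulfiding of the nickel surface may stop hydrogenolysis of the benzyl ether before it is complete, and pushing the conditions risks the onset of arene saturation. The fallback separates the two events and removes the benzyl group without hydrogen.
- It sets out from 18.
- Nickel boride made in the flask (NiCl2·6H2O, NaBH4, MeOH–THF, 0 °C) desulfurises only and gives 19, now isolated.
- BCl3 with pentamethylbenzene as cation scavenger (CH2Cl2, −78 °C) cleaves the aryl benzyl ether while sparing the methyl ether, and the fallback comes back at 20.

**Step 6.** If the catalyst is under-poisoned, benzyl ether hydrogenolysis will accompany alkene saturation; if over-poisoned, reduction of the E isomer stalls. The fallback is a non-catalytic diimide reduction (TsNHNH2, NaOAc, DME–H2O, reflux), which cannot cleave benzyl ethers. It sets out from 10 and comes back at 11.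

## Further compounds

F1 | step 10 | 20-membered cyclic sulfone (S,S-dioxide of 15) | COc1ccc2cc1Oc1ccc(cc1)CCc1ccc(OCc3ccccc3)c(c1)Oc1cccc(c1)CS(=O)(=O)C2
F2 | step 10 | 19-membered macrocyclic stilbene (ring D–CH=CH–ring A, ring C O-benzyl; E/Z mixture, geometry undefined) | COc1ccc2cc1Oc1ccc(cc1)CCc1ccc(OCc3ccccc3)c(c1)Oc1cccc(c1)C=C2
F3 | step 9 | open-chain bis(S-acetyl) derivative: both benzylic bromides of 13 replaced by SC(O)CH3 | COc1ccc(CSC(C)=O)cc1Oc1ccc(CCc2ccc(OCc3ccccc3)c(Oc3cccc(CSC(C)=O)c3)c2)cc1
F4 | step 9 | open-chain bis(benzylic) dithiol | COc1ccc(CS)cc1Oc1ccc(CCc2ccc(OCc3ccccc3)c(Oc3cccc(CS)c3)c2)cc1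
F5 | step 9 | 21-membered cyclic disulfide (ring D–CH2–S–S–CH2–ring A) | COc1ccc2cc1Oc1ccc(cc1)CCc1ccc(OCc3ccccc3)c(c1)Oc1cccc(c1)CSSC2
F0 | step 4 | none | none
F0 | step 11 | none | none
F0 | step 6 | none | none
A1 | alternative 1 | open-chain ring D arylacetic acid with ring C mesylate and unsubstituted 2-aryloxyanisole ring A | OC(=O)Cc1cccc(Oc2cc(CCc3ccc(Oc4ccccc4OC)cc3)ccc2OS(C)(=O)=O)c1
A2 | alternative 1 | macrocyclic aryl ketone (carbonyl on ring A C4, ring C mesylate) | COc1ccc2cc1Oc1ccc(cc1)CCc1ccc(OS(C)(=O)=O)c(c1)Oc1cccc(c1)CC2=O
A3 | alternative 2 | open-chain ring B phenol with 2-fluoro-4-alkylbenzaldehyde ring A (ring C O-benzyl) | O=Cc1ccc(CCc2cccc(Oc3cc(CCc4ccc(O)cc4)ccc3OCc3ccccc3)c2)cc1F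
A4 | alternative 2 | macrocyclic ring A aldehyde (formyl in place of the methoxyl, ring C O-benzyl) | O=Cc1ccc2cc1Oc1ccc(cc1)CCc1ccc(OCc3ccccc3)c(c1)Oc1cccc(c1)CC2
A5 | alternative 3 | open bis(bibenzyl) with 3,5-dibromo-4-hydroxyphenyl ring C and 3-hydroxyphenyl ring D | COc1ccc(CCc2cccc(O)c2)cc1Oc1ccc(CCc2cc(Br)c(O)c(Br)c2)cc1
A6 | alternative 3 | monobromo macrocycle (target with Br on ring C C3) | COc1ccc2cc1Oc1ccc(cc1)CCc1cc(Br)c(O)c(c1)Oc1cccc(c1)CC2
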